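## Structural features

Triphloroethol A (C18H14O9) is a linear trimer of phloroglucinol: three benzene rings joined only by two diaryl ether oxygens, ring A–O–ring B–O–ring C. Ring A is a 3,5-dihydroxyphenyl group. Ring B carries the ring A oxygen at B1, hydroxyls at B2 and B4 and the ring C oxygen at B6, so its two ether oxygens sit on neighbouring carbons. Ring C is a 2,4,6-trihydroxyphenyl group bound through C1. There is no stereocentre and no double-bond geometry, so the problem is one of position only. The seven free phenolic hydroxyls on three very electron-rich rings make the final compound prone to air oxidation and to electrophilic attack at the ring carbons between two oxygens, so the hydroxyls should stay masked until the last step. The real difficulty is the crowded B1/B6/C1 region: the C1–O bond of ring C is flanked by the oxygenated carbons C2 and C6 and faces the B1 aryloxy group, which is the worst case for any aryl–oxygen coupling. The key step exploits the oxygen pattern of ring C (oxygen on C1, C2, C4 and C6, hydrogen on C3 and C5). This pattern lets C1–C2 be read as a ketene oxidised at both carbons and C3–C4 and C5–C6 as two alkoxyacetylene units, so ring C can be grown on the B6 oxygen from an oxyacetyl chain.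

## Logic of the disconnections

18 to 17. The six O–alkyl bonds (four O–CH3 on rings A and B, two O–CH2CH3 on ring C) are cut. The seven hydroxyls have to be masked throughout, and small alkyl ethers survive every earlier step and fall in one Lewis-acid dealkylation. The gain is an air-stable penultimate compound that can be purified on silica. The forward step must cleave ethyl as well as methyl ethers completely without touching the two diaryl ether bonds.

17 to 9 and two molecules of 10. Ring C is cut at C1–C6, C5–C4 and C2–C3; C1–C2 remains as the two carbons of the oxyacetyl chain of 9. The cut is made here because it removes ring C altogether and leaves no aryl–oxygen bond to be formed at the doubly flanked C1. The gain is a two-ring acid chloride and a commercial two-carbon alkyne. The forward step must take up two molecules of 10 head-to-tail, one after the other, in a single vessel.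

9 to 8 to 7. The acyl C–Cl bond and then the ester O–CH3 bond are changed back. The ester is the storable form that is carried through the earlier steps. The demand is a chlorination mild and neutral enough for the strongly nucleophilic rings A and B.

7 to 5 and 6. The bond between the B1 oxygen and ring A is cut. The ring A carbon is unhindered (two CH neighbours), so the crowded oxygen of 5 meets an unhindered aryl partner in a room-temperature Chan–Lam coupling that tolerates the ester. The gain is two single-ring fragments. The demand is O-arylation of a phenol flanked by two oxygen substituents without oxidising it.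

5 to 3. The B1–O bond is traced back to a B1–CHO bond (Dakin-type oxidation through a Baeyer–Villiger aryl shift). The formyl group already sits at B1 in the commercial aldehyde, and replacing it by hydroxyl creates the 1,2,3,5-oxygen pattern of ring B with its two neighbouring oxygens already differentiated. The demand is aryl migration in preference to hydride migration, and survival of the ester.

3 to 1 and 2. The O–CH2 bond at the B6 oxygen is cut. This SN2 alkylation replaces the hindered aryl–oxygen coupling. Placing it first lets the two-carbon chain that becomes C1–C2 of ring C also protect the B6 oxygen through the oxidation and the arylation, so no separate protecting group is put on and taken off. The demand is O-alkylation without aldol ring closure of the product to a benzofuran.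

## Other disconnections considered

Alternative 1: Both carbon–oxygen bonds at B6 and B1 of ring B are cut and traced to the two carbons of the strained triple bond of an aryne; the key-step product is 2,4-dimethoxy-6-(2,4,6-trimethoxyphenoxy)phenol A1.
- Forward key step: iodine–magnesium exchange on 2-iodo-3,5-dimethoxyphenyl 4-chlorobenzenesulfonate A2 with iPrMgCl and loss of the sulfonate would release 3,5-dimethoxybenzyne A3. The chloromagnesium salt of 2,4,6-trimethoxyphenol A4 would add through oxygen at the aryne carbon remote from the methoxy group (B6), since the aryl anion then sits at B1 next to that methoxy group. B(OMe)3 and then H2O2 would turn the B1–Mg bond into the hydroxyl of A1. Chan–Lam coupling of A1 with 6 and demethylation would complete 18.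
- In favour: two neighbouring oxygens are set in one flask with regiochemistry dictated by the alkoxy-substituted aryne. Ring C is bought as A4 and not built. Only methyl ethers are used. The sequence is about five steps (iodination of 3,5-dimethoxyphenol A5, sulfonylation, aryne step, arylation, demethylation); on step count this alternative is the better.
- Against: the nucleophile is a phenoxide whose oxygen is flanked by two methoxy groups and is weakly nucleophilic as its magnesium salt, so the crowded C1–O bond of ring C has to form in the very step in which a short-lived aryne must be intercepted. C-arylation of the ambident phenoxide and addition of iPrMgCl itself are plausible competitors. The arylmagnesium at B1 lies between two oxygen substituents and must be borylated and oxidised in the presence of electron-rich rings. Iodination of A5 at C2 and not at C4 is not assured.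
- Comparison: structurally, alternative 1 meets the hindered aryl–oxygen bond head-on, whereas the chosen plan replaces it by an SN2 alkylation and a ring construction. Both plans then need the same Chan–Lam arylation of a doubly flanked phenol, so they are equal on that point. Mechanistically both rely on polar regiocontrol (aryne distortion against ynol ether polarity). The aryne route stacks three organometallic events in one flask, against a neutral thermal cascade in the chosen plan.

Alternative 2: The B4–B5 bond of ring B is cut; the key-step product is the hydroquinone 2-isopropoxy-6-(2,4,6-trimethoxyphenoxy)benzene-1,4-diol A6.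
- Forward key step: heating 4-hydroxy-3-isopropoxy-4-[1-(2,4,6-trimethoxyphenoxy)ethenyl]cyclobut-2-en-1-one A7 in toluene or xylene would open the four-membered ring (conrotatory, 4π) to a dienylketene. 6π-Electrocyclisation would join the ketene carbon (B4) to the vinyl terminus (B5), and tautomerisation would give A6. A7 would come from the α-lithio derivative (t-BuLi) of 2-(ethenyloxy)-1,3,5-trimethoxybenzene A8 and the ketone carbonyl of 3-isopropoxycyclobut-3-ene-1,2-dione A9.
- In favour: this thermal ring expansion of 4-alkenyl-4-hydroxycyclobutenones is long established and unimolecular, so the key step rests on firmer precedent than the two-component cascade chosen here; on this point alternative 2 is the better. The oxygen pattern of ring B is written into the four-membered ring and cannot scramble. Mechanistically the two plans are equals, since both pass through a cyclobutenone opening and a dienylketene 6π closure.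
- Against: A6 has two free hydroxyls, and the one that must carry ring A (B1) is the more hindered, so the B4 hydroxyl would have to be masked selectively before coupling with 6. The crowded ring C–O bond is not avoided but moved into the preparation of A8 from the hindered phenol A4. Lithiation of A8 at the vinyl carbon must compete with metalation of the ring carbons between two methoxy groups. A9 needs a partial reduction of a dialkyl squarate.
- Comparison: semisquarate, vinyl ether, addition, thermolysis, selective protection, arylation and a deprotection that removes three kinds of group come to roughly nine or ten operations against seven. The chosen plan is shorter and uses one class of protecting group.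

Alternative 3: The B2–B3 bond of ring B is cut; the key-step product is 4-(3,5-dimethoxyphenoxy)-5-(2,4,6-trimethoxyphenoxy)benzene-1,3-diol A10.
- Forward key step: lithium diisopropylamide (THF, −78 °C to room temperature) would deprotonate the 6-methyl group of 3-(3,5-dimethoxyphenoxy)-6-methyl-4-(2,4,6-trimethoxyphenoxy)-2H-pyran-2-one A11. The dienolate would open at the ring O–C2 bond to a ketene enolate, whose methylene carbon (B3) would bond to the ketene carbon (B2), and tautomerisation would give A10. A11 would be assembled from 4-hydroxy-6-methyl-2H-pyran-2-one A12.
- In favour: A10 already holds all three rings, both ether bridges and the free B2 and B4 hydroxyls, so only five methyl ethers separate it from 18. No ethyl ethers and no later arylation are needed. On convergence and on the length of the end-game this alternative is the better, and at about six steps it is at least the equal on total count.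
- Against: two different aryloxy groups must be placed on the adjacent carbons C3 and C4 of A11. The C4–O bond by addition–elimination of the phenoxide of A4 on an activated derivative of A12 is plausible. The C3–O bond to 3,5-dimethoxyphenol A5, next to that bulky group, would need a copper-mediated coupling on a 3-halopyranone of the very kind the chosen plan is built to avoid. The isomerisation is the least secure point: 6-methyl anions of 4-oxygenated pyranones are normally stable enough to be alkylated, so ring opening would have to outrun attack of the amide base at the lactone carbonyl or at C4 with loss of an aryloxide.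
- Comparison: structurally, alternative 3 closes the central ring last and is the most convergent, whereas the chosen plan builds an outer ring last on a finished A–B unit. Mechanistically it is an anionic process on a substrate with two vinylogous leaving groups, against a neutral thermal cascade whose two halves each have close precedent.

Key step: step 6

Remark: intermediates 12, 14 and 16 each hold one sp3 stereocentre, would form as racemates and lose that centre on aromatisation, so they are drawn without configuration; 10 is taken as its commercial solution in hexanes, and free phenols are handled under argon.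

## Steps

Step 1
Reactants: 1 2-hydroxy-4,6-dimethoxybenzaldehyde; 2 methyl bromoacetate
Product: 3 methyl 2-(2-formyl-3,5-dimethoxyphenoxy)acetate
Conditions: K2CO3, acetone, reflux
Reagents that add atoms: none
Why: Williamson O-alkylation of the only phenol of 1 by an activated primary bromide; the temperature stays below that needed for base-induced aldol closure of the product to a benzofuran.

Step 2
Reactants: 3 methyl 2-(2-formyl-3,5-dimethoxyphenoxy)acetate
Product: 5 methyl 2-(2-hydroxy-3,5-dimethoxyphenoxy)acetate, via aryl formate 4 (not isolated)
Conditions: mCPBA, NaHCO3, CH2Cl2, 0 °C to rt; aq Na2S2O3 wash; then Et3N, MeOH, rt, argon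
Reagents that add atoms: mCPBA (3-chloroperoxybenzoic acid), OOC(=O)c1cccc(Cl)c1
Why: Baeyer–Villiger oxidation with Dakin-type outcome; the 2,4,6-trioxygenated aryl group should migrate far faster than hydride to give formate 4, which protects the ring from over-oxidation until the peracid is quenched. Methanolysis then frees the phenol while the methyl ester is unchanged, since its exchange with methanol is degenerate.

Step 3
Reactants: 5 methyl 2-(2-hydroxy-3,5-dimethoxyphenoxy)acetate; 6 (3,5-dimethoxyphenyl)boronic acid
Product: 7 methyl 2-[2-(3,5-dimethoxyphenoxy)-3,5-dimethoxyphenoxy]acetate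
Conditions: Cu(OAc)2 (2 equiv), pyridine, 4 Å molecular sieves, CH2Cl2, dry air, rt
Reagents that add atoms: none
Why: Chan–Lam O-arylation; the hindered partner is the phenol, while 6 has two free ortho positions, the combination this coupling tolerates at room temperature, and the ester is inert.

Step 4
Reactants: 7 methyl 2-[2-(3,5-dimethoxyphenoxy)-3,5-dimethoxyphenoxy]acetate
Product: 8 2-[2-(3,5-dimethoxyphenoxy)-3,5-dimethoxyphenoxy]acetic acid
Conditions: LiOH, THF/H2O, rt; then 1 M HCl to pH 2
Reagents that add atoms: lithium hydroxide, [Li+].[OH-]
Why: saponification of an unhindered methyl ester; aryl ethers are inert and acidification should give the free acid.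

Step 5
Reactants: 8 2-[2-(3,5-dimethoxyphenoxy)-3,5-dimethoxyphenoxy]acetic acid
Product: 9 2-[2-(3,5-dimethoxyphenoxy)-3,5-dimethoxyphenoxy]acetyl chloride
Conditions: 1-chloro-N,N,2-trimethylprop-1-en-1-amine, CH2Cl2, 0 °C to rt; solvent exchanged for toluene, crude used at once
Reagents that add atoms: 1-chloro-N,N,2-trimethylprop-1-en-1-amine, CC(C)=C(Cl)N(C)C
Why: conversion of the acid to the acid chloride by an α-chloroenamine under neutral conditions; no HCl and no chloroiminium or oxalyl electrophile is present to attack the nucleophilic rings A and B, and the amide by-product is inert in step 6.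

Step 6
Reactants: 9 2-[2-(3,5-dimethoxyphenoxy)-3,5-dimethoxyphenoxy]acetyl chloride; 10 ethoxyacetylene (two equivalents incorporated)
Product: 17 2-[2-(3,5-dimethoxyphenoxy)-3,5-dimethoxyphenoxy]-3,5-diethoxyphenol, via aryloxyketene 11 (not isolated), via aryloxycyclobutenone 12 (not isolated), via vinylketene 13 (not isolated), via vinylcyclobutenone 14 (not isolated), via dienylketene 15 (not isolated), via cyclohexadienone 16 (not isolated)
Conditions: 10 (6 equiv), Et3N (1.3 equiv), toluene, slow addition of 9 at 0 °C, then rt; filtration from Et3NHCl under argon; sealed vessel, 80 °C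
Reagents that add atoms: none
Why: Proposed new method: Et3N should dehydrochlorinate 9 to aryloxyketene 11, whose carbonyl carbon (future C2) is attacked by the nucleophilic CH carbon of 10 while the ethoxy-bearing carbon (future C6) bonds to the ketene α-carbon (future C1), giving cyclobutenone 12 by (2+2) cycloaddition. At 80 °C 12 should open by conrotatory 4π-electrocyclic cleavage of C1–C2, the aryloxy donor turning outward, to vinylketene 13, which takes up a second 10 in the same sense (C2–C3 and C5–C4) to give 14. Reversible 4π opening of 14 gives dienylketene 15, and the isomer with the two chain ends cis closes ring C by thermal disrotatory 6π-electrocyclisation, which re-forms C1–C2 and gives 16; enolisation gives phenol 17. The closest known reaction types are the (2+2) cycloaddition of ketenes with alkoxyacetylenes to 3-alkoxycyclobutenones and the Danheiser benzannulation of cyclobutenones with ynol ethers; new here are their union in one vessel and the use of an aryloxy-substituted aldoketene and a 4-aryloxycyclobutenone. Ring C is the only ring that persists, and it is closed by the pericyclic six-electron step, the two four-membered rings being transient. No stereocentre survives, since the sp3 carbons of 12, 14 and 16 disappear on aromatisation. The step needs head-to-tail orientation in both alkyne uptakes, which the opposed polarities of ynol ether and ketene (CH carbon to ketene carbonyl carbon) should secure, giving the 2,4,6-oxygen pattern. It also needs cycloaddition to outrun ketene self-condensation, which slow addition of 9 into excess 10 and a temperature below the retro-ene fragmentation of 10 are meant to secure.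

Step 7
Reactants: 17 2-[2-(3,5-dimethoxyphenoxy)-3,5-dimethoxyphenoxy]-3,5-diethoxyphenol
Product: 18 Triphloroethol A, 2-[2-(3,5-dihydroxyphenoxy)-3,5-dihydroxyphenoxy]benzene-1,3,5-triol
Conditions: BBr3 (12 equiv), CH2Cl2, −78 °C to rt; then H2O, 0 °C, argon
Reagents that add atoms: none
Why: Lewis-acid ether cleavage; BBr3 coordinates each alkoxy oxygen and bromide attacks the alkyl carbon by SN2, so methyl and ethyl ethers should both fall with excess reagent, while the diaryl ether bonds have no sp3 carbon to attack and stay intact.

## Compound list

1 | 2-hydroxy-4,6-dimethoxybenzaldehyde | COc1cc(O)c(C=O)c(OC)c1 | starting material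
2 | methyl bromoacetate | COC(=O)CBr | starting material
3 | methyl 2-(2-formyl-3,5-dimethoxyphenoxy)acetate | COC(=O)COc1cc(OC)cc(OC)c1C=O | intermediate
4 | methyl 2-[2-(formyloxy)-3,5-dimethoxyphenoxy]acetate | COC(=O)COc1cc(OC)cc(OC)c1OC=O | intermediate
5 | methyl 2-(2-hydroxy-3,5-dimethoxyphenoxy)acetate | COC(=O)COc1cc(OC)cc(OC)c1O | intermediate
6 | (3,5-dimethoxyphenyl)boronic acid | COc1cc(OC)cc(B(O)O)c1 | starting material
7 | methyl 2-[2-(3,5-dimethoxyphenoxy)-3,5-dimethoxyphenoxy]acetate | COC(=O)COc1cc(OC)cc(OC)c1Oc1cc(OC)cc(OC)c1 | intermediate
8 | 2-[2-(3,5-dimethoxyphenoxy)-3,5-dimethoxyphenoxy]acetic acid | OC(=O)COc1cc(OC)cc(OC)c1Oc1cc(OC)cc(OC)c1 | intermediate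
9 | 2-[2-(3,5-dimethoxyphenoxy)-3,5-dimethoxyphenoxy]acetyl chloride | COc1cc(OCC(Cl)=O)c(Oc2cc(OC)cc(OC)c2)c(OC)c1 | intermediate
10 | ethoxyacetylene | CCOC#C | starting material
11 | 2-[2-(3,5-dimethoxyphenoxy)-3,5-dimethoxyphenoxy]ethen-1-one (aryloxyketene) | O=C=COc1cc(OC)cc(OC)c1Oc1cc(OC)cc(OC)c1 | intermediate
12 | 4-[2-(3,5-dimethoxyphenoxy)-3,5-dimethoxyphenoxy]-3-ethoxycyclobut-2-en-1-one (racemic) | CCOC1=CC(=O)C1Oc1cc(OC)cc(OC)c1Oc1cc(OC)cc(OC)c1 | intermediate
13 | (3Z)-4-[2-(3,5-dimethoxyphenoxy)-3,5-dimethoxyphenoxy]-3-ethoxybuta-1,3-dien-1-one | O=C=C/C(OCC)=C/Oc1cc(OC)cc(OC)c1Oc1cc(OC)cc(OC)c1 | intermediate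
14 | 4-{(1Z)-2-[2-(3,5-dimethoxyphenoxy)-3,5-dimethoxyphenoxy]-1-ethoxyethenyl}-3-ethoxycyclobut-2-en-1-one (racemic) | CCOC1=CC(=O)C1/C(OCC)=C/Oc1cc(OC)cc(OC)c1Oc1cc(OC)cc(OC)c1 | intermediate
15 | (3E,5Z)-6-[2-(3,5-dimethoxyphenoxy)-3,5-dimethoxyphenoxy]-3,5-diethoxyhexa-1,3,5-trien-1-one | O=C=C/C(OCC)=C\C(OCC)=C\Oc1cc(OC)cc(OC)c1Oc1cc(OC)cc(OC)c1 | intermediate
16 | 6-[2-(3,5-dimethoxyphenoxy)-3,5-dimethoxyphenoxy]-3,5-diethoxycyclohexa-2,4-dien-1-one (racemic) | O=C1C=C(OCC)C=C(OCC)C1Oc1cc(OC)cc(OC)c1Oc1cc(OC)cc(OC)c1 | intermediate
17 | 2-[2-(3,5-dimethoxyphenoxy)-3,5-dimethoxyphenoxy]-3,5-diethoxyphenol | CCOc1cc(O)c(Oc2cc(OC)cc(OC)c2Oc2cc(OC)cc(OC)c2)c(OCC)c1 | intermediate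
18 | Triphloroethol A, 2-[2-(3,5-dihydroxyphenoxy)-3,5-dihydroxyphenoxy]benzene-1,3,5-triol | Oc1cc(O)cc(Oc2c(O)cc(O)cc2Oc2c(O)cc(O)cc2O)c1 | target

## Step count and least certain steps

Total step count: 7. Longest linear sequence: 7 steps (1 to 3, 5, 7, 8, 9, 17, 18).

Step 6 (key step, proposed new method).
- What may go wrong: self-condensation of the aryloxyketene (dimerisation, or acylation of its ammonium enolate) may outpace the first cycloaddition. In the thermal stage, the phenol already formed may capture vinylketene 13 by O-acylation, and 10 fragments by retro-ene reaction if the temperature is raised much above 80 °C. The cause is that three bimolecular events must each beat a competing pathway of a very reactive ketene. A short K2CO3/MeOH treatment of the crude product would return any O-acylated material to 17.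
- Fallback (known chemistry; ring C is bought, not built): it sets out from 1. Benzylation (benzyl bromide, K2CO3, DMF) would give 2-(benzyloxy)-4,6-dimethoxybenzaldehyde F1. Baeyer–Villiger oxidation with mCPBA would give 2-(benzyloxy)-4,6-dimethoxyphenyl formate F2, and methanolysis 2-(benzyloxy)-4,6-dimethoxyphenol F3. Chan–Lam coupling with 6 would give 1-(benzyloxy)-2-(3,5-dimethoxyphenoxy)-3,5-dimethoxybenzene F4. Hydrogenolysis (H2, zerovalent palladium on carbon, EtOAc) would give 2-(3,5-dimethoxyphenoxy)-3,5-dimethoxyphenol F5. Ullmann-type coupling of F5 with commercial 2-iodo-1,3,5-trimethoxybenzene (copper monoiodide CuI, picolinic acid, K3PO4, DMSO, 90 °C) would give 2-[2-(3,5-dimethoxyphenoxy)-3,5-dimethoxyphenoxy]-1,3,5-trimethoxybenzene F6. BBr3 demethylation of F6 comes back to the route at 18.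

Step 3.
- What may go wrong: oxidation of the very electron-rich phenol 5 by divalent copper and air (quinone formation or oxidative coupling) may compete with slow transmetalation at an oxygen flanked on both sides, and 6 may be lost by protodeboronation.
- Fallback: it sets out from 5. A non-oxidative Ullmann-type coupling with commercial 1-iodo-3,5-dimethoxybenzene (copper monoiodide CuI, picolinic acid, K3PO4, DMSO, 80 °C, argon) changes both the aryl donor and the mechanism and comes back to the route at 7.

Step 5.
- What may go wrong: the acyl chloride may close onto the activated ring B carbon B5 next to the oxyacetyl chain (intramolecular Friedel–Crafts acylation), or hydrolyse during the solvent exchange, because ring B is strongly activated by its ether oxygens.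
- Fallback: it sets out from 8 and avoids the acid chloride. 4-Methylbenzenesulfonyl chloride and Et3N in toluene in the presence of 10 would form the mixed anhydride 2-[2-(3,5-dimethoxyphenoxy)-3,5-dimethoxyphenoxy]acetic 4-methylbenzenesulfonic anhydride F7. F7 would lose sulfonate under Et3N and come back to the route at ketene 11 inside step 6.

Step 7.
- What may go wrong: cleavage of the two ethyl ethers, which is slower than that of the methyl ethers, may stay incomplete, and the free heptaphenol may be lost by oxidation during chromatography.
- Fallback: it sets out from 17. After the BBr3 treatment the crude polyphenol is not purified but acetylated (acetic anhydride, pyridine) to triphloroethol A heptaacetate F8. F8 can be freed from partly alkylated material on silica, and acid-catalysed methanolysis (HCl, MeOH, argon) comes back to the route at 18.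

## Further compounds

F1 | step 6 | 2-(benzyloxy)-4,6-dimethoxybenzaldehyde | COc1cc(OCc2ccccc2)c(C=O)c(OC)c1
F2 | step 6 | 2-(benzyloxy)-4,6-dimethoxyphenyl formate | COc1cc(OCc2ccccc2)c(OC=O)c(OC)c1
F3 | step 6 | 2-(benzyloxy)-4,6-dimethoxyphenol | COc1cc(OCc2ccccc2)c(O)c(OC)c1
F4 | step 6 | 1-(benzyloxy)-2-(3,5-dimethoxyphenoxy)-3,5-dimethoxybenzene | COc1cc(OC)cc(Oc2c(OC)cc(OC)cc2OCc2ccccc2)c1
F5 | step 6 | 2-(3,5-dimethoxyphenoxy)-3,5-dimethoxyphenol | COc1cc(O)c(Oc2cc(OC)cc(OC)c2)c(OC)c1
F6 | step 6 | 2-[2-(3,5-dimethoxyphenoxy)-3,5-dimethoxyphenoxy]-1,3,5-trimethoxybenzene | COc1cc(OC)cc(Oc2c(OC)cc(OC)cc2Oc2c(OC)cc(OC)cc2OC)c1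
F0 | step 3 | none | none
F7 | step 5 | 2-[2-(3,5-dimethoxyphenoxy)-3,5-dimethoxyphenoxy]acetic 4-methylbenzenesulfonic anhydride | COc1cc(OC)cc(Oc2c(OC)cc(OC)cc2OCC(=O)OS(=O)(=O)c2ccc(C)cc2)c1
F8 | step 7 | triphloroethol A heptaacetate | CC(=O)Oc1cc(OC(C)=O)cc(Oc2c(OC(C)=O)cc(OC(C)=O)cc2Oc2c(OC(C)=O)cc(OC(C)=O)cc2OC(C)=O)c1
A1 | alternative 1 | 2,4-dimethoxy-6-(2,4,6-trimethoxyphenoxy)phenol | COc1cc(OC)c(O)c(Oc2c(OC)cc(OC)cc2OC)c1
A2 | alternative 1 | 2-iodo-3,5-dimethoxyphenyl 4-chlorobenzenesulfonate | COc1cc(OC)c(I)c(OS(=O)(=O)c2ccc(Cl)cc2)c1
A3 | alternative 1 | 3,5-dimethoxybenzyne | COC1=CC(OC)=CC#C1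
A4 | alternative 1 | 2,4,6-trimethoxyphenol | COc1cc(OC)c(O)c(OC)c1
A5 | alternative 1 | 3,5-dimethoxyphenol | COc1cc(O)cc(OC)c1
A6 | alternative 2 | 2-isopropoxy-6-(2,4,6-trimethoxyphenoxy)benzene-1,4-diol | CC(C)Oc1cc(O)cc(Oc2c(OC)cc(OC)cc2OC)c1O
A7 | alternative 2 | 4-hydroxy-3-isopropoxy-4-[1-(2,4,6-trimethoxyphenoxy)ethenyl]cyclobut-2-en-1-one (racemic) | CC(C)OC1=CC(=O)C1(O)C(=C)Oc1c(OC)cc(OC)cc1OC
A8 | alternative 2 | 2-(ethenyloxy)-1,3,5-trimethoxybenzene | C=COc1c(OC)cc(OC)cc1OC
A9 | alternative 2 | 3-isopropoxycyclobut-3-ene-1,2-dione | CC(C)OC1=CC(=O)C1=O
A10 | alternative 3 | 4-(3,5-dimethoxyphenoxy)-5-(2,4,6-trimethoxyphenoxy)benzene-1,3-diol | Oc1cc(O)c(Oc2cc(OC)cc(OC)c2)c(Oc2c(OC)cc(OC)cc2OC)c1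
A11 | alternative 3 | 3-(3,5-dimethoxyphenoxy)-6-methyl-4-(2,4,6-trimethoxyphenoxy)-2H-pyran-2-one | Cc1cc(Oc2c(OC)cc(OC)cc2OC)c(Oc2cc(OC)cc(OC)c2)c(=O)o1
A12 | alternative 3 | 4-hydroxy-6-methyl-2H-pyran-2-one | Cc1cc(O)cc(=O)o1
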